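Early on, Tuesday's flask moves fast: target reaches 38.0% by 0.333 d, while substrate has fallen to 17.5%. The catalyst acts on the substrate, and the readings follow target and substrate.

the same everywhere: substrate 0.80 M
- Tuesday's: catalyst 5 mol%; temperature 5 °C; the very flask that is asked about, followed so far
- Friday's: catalyst 7.5 mol%; temperature −10 °C; run made earlier
- flask: catalyst 5 mol%; temperature 5 °C; time 5.0 d

Tuesday's run (percent of the substrate charged)

| time / d | target / % | substrate / % |
|---|---|---|
| 0.333 | 38.0 | 17.5 |
| 0.500 | 43.8 | 12.6 |
| 0.833 | 54.0 | 8.2 |
| 1.04 | 55.0 | 6.1 |
| 1.67 | 61.9 | 5.4 |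
| 2.50 | 67.6 | 4.2 |
| 4.00 | 71.7 | 4.4 |

Friday's run (percent of the substrate charged)

| time / h | target / % | substrate / % |
|---|---|---|
| 6.00 | 13.4 | 49.1 |
| 12.0 | 19.4 | 26.3 |
| 20.0 | 25.5 | 12.7 |
| 30.0 | 25.9 | 7.2 |
| 40.0 | 30.7 | 5.2 |
| 48.0 | 31.3 | 4.1 |

(standard deviation of a reading: 1 percentage point)

- percent here means substrate units held: one homo dimer counts as two
- removed target is counted in
- steps under discussion: substrate + catalyst <-> target + catalyst; substrate + catalyst <-> isomer of the product B + catalyst; 2 substrate -> homo dimer; substrate + catalyst <-> isomer of the product A + catalyst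
- additions bring no volume worth counting

- north: at 5.0 d take out 90% of the target then present, then wait 2.5 d
- west: at 5.0 d add catalyst, 100% of the amount charged, then wait 2.5 d
- south: change nothing and wait 2.5 d more
- south-west: at 5.0 d raise the temperature by 15 K, then wait 2.5 d

1. target, in percent of the substrate first charged, at 5.0 d
2. what to do for the largest gain in target; "none" if nothing gains more than 2 percentage points (north / west / south / south-west / none)
3. target present, with what was taken out counted in, in percent of the substrate first charged, after north
4. target present, with what was taken out counted in, in percent of the substrate first charged, after west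

At 4.00 d the two columns leave 23.9% of the charge unshown. I call this the hidden share, the percent of the charge that is neither target nor substrate. Its zero is a flask where the two columns add up to the charge. It holds both isomers and the homo dimer.

Now I draw the curve. The hidden share stands at 44.5% at the first reading. At 0.500 d it is 43.6%, and target crosses it there, at 43.8%. The knee comes next: [substrate] reads 4.2% at 2.50 d and 4.4% at 4.00 d, flat within the scatter. Over that stretch the hidden share falls from 28.2% to 23.9%, a loss of 4.3 percentage points, and target gains 4.1 points. So target now grows while the hidden share falls, which I read as a passage from kinetic to thermodynamic control.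

I continue that pace to 5.0 d. The hidden share comes to 21.0%. With substrate at its last reading, target is 74.6%. Friday's flask, colder and with more catalyst, still hides 64.6% at 48.0 h.

The forecast gives 73.3% (72% to 75%), below my figure. It chooses north, with 85% after north and 75.6% after west. Its ground: “target is being fed by a kinetic isomer draining back through substrate”.

The flask gives 74.8%. The best option is north, gaining 11 points to reach 85.8%, while west reaches 80.5%.

    substrate + catalyst ⇌ target + catalyst, rate k1*[substrate]*[catalyst] forward; the back reaction follows from the equilibrium constant (K = 28.0, k = 0.0500 M⁻¹ min⁻¹, Ea = 72.0 kJ mol⁻¹, ΔH = −34.0 kJ mol⁻¹)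
    substrate + catalyst ⇌ isomer of the product B + catalyst, rate k2*[substrate]*[catalyst] forward; the back reaction follows from the equilibrium constant (K = 0.650, k = 0.0590 M⁻¹ min⁻¹, Ea = 53.0 kJ mol⁻¹, ΔH = −77.0 kJ mol⁻¹)
    2 substrate → homo dimer (k = 6.00 × 10⁻⁶ M⁻¹ min⁻¹, Ea = 81.0 kJ mol⁻¹)
    substrate + catalyst ⇌ isomer of the product A + catalyst, rate k4*[substrate]*[catalyst] forward; the back reaction follows from the equilibrium constant (K = 4.50, k = 0.0410 M⁻¹ min⁻¹, Ea = 63.0 kJ mol⁻¹, ΔH = −28.0 kJ mol⁻¹)
    (constants at 5 °C)

At 5.0 d the flask hides 21.7%, down from 23.9% read at 4.00 d, and isomer of the product A holds 19.3%. At that time the relaxation half-life of substrate and target, by the step between them alone, is 0.232 d, shorter than the 5.0 d waited, and the backward rate of the step from substrate to target stands at 77.2% of its forward rate. A neighbour flask kept at −20 °C hides 74.0% at 5.0 d, and isomer of the product B holds 50.4% there.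

The runs are calculated for an exercise.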